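**Strategy.** Ring B holds quaternary C10 (methyl C20) next to C9, and C8 and C9 each carry one exocyclic carbon (C17, C11). A four-carbon alkynoate leaves exactly this pattern after bridging the termini C7 and C10 of a ring A vinylcyclohexene. The plan therefore cuts C7–C8 and C9–C10. One intermolecular Diels–Alder reaction closes ring B, forms both bonds, sets C10 and installs C11 and C17 at useful oxidation levels. Its precursor is an enantiopure 1-vinyl-2-methylcyclohexene with a 3β-silyloxy group cis to the 4β-methyl group and a fluoride-labile 4α-ester (C18). The C12–C16 side chain follows by sulfone alkylation; C3 is inverted late.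

Key step: step 12

**Remarks**
- Labdane numbering and α/β descriptors are used for all compounds, including the monocyclic ones. C17 is the exocyclic methylene carbon, C18 the 4α-carboxyl carbon, C19 the 4β-methyl and C20 the methyl on C10. The target is (3R,4S,5R,9S,10R,13E).
- Assumption on the chemistry: hydride, transfer-hydrogenation or yeast reduction of 2-allyl-2-methylcyclohexane-1,3-dione is taken to place the hydroxyl cis to the allyl group. Diene 17 needs the oxygen cis to the methyl group, so C4 is built by a Claisen shift anti to a C3 silyl ether.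
- C18 travels as a 2-(trimethylsilyl)ethyl ester. This distinguishes it from the C11 methyl ester, and it leaves with fluoride. That avoids forcing cleavage of a crowded methyl ester beside the acetate, the allylic alcohol and the exocyclic alkene.

**Step 1**
Reactants: 1 2-methylcyclohexane-1,3-dione
Product: 2 3-iodo-2-methylcyclohex-2-en-1-one
Conditions: PPh3, I2, Et3N, MeCN, reflux
Reagents that add atoms: iodine, II
Why: The enol oxygen of the vinylogous acid is activated by the iodophosphonium salt and replaced by iodide in an addition–elimination, a standard conversion of cyclic 1,3-diones into β-iodo enones.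

**Step 2**
Reactants: 2 3-iodo-2-methylcyclohex-2-en-1-one
Product: 3 (S)-3-iodo-2-methylcyclohex-2-en-1-ol
Conditions: (R)-2-methyl-CBS-oxazaborolidine (0.1 equiv), BH3·SMe2, THF, −20 °C
Reagents that add atoms: none
Why: Corey–Bakshi–Shibata reduction in which the substituted alkene arm acts as the large group, so the (R)-catalyst should give the (S)-carbinol, the 3β-oxygen of ring A.

**Step 3**
Reactants: 3 (S)-3-iodo-2-methylcyclohex-2-en-1-ol
Product: 4 (S)-tert-butyl[(3-iodo-2-methylcyclohex-2-en-1-yl)oxy]dimethylsilane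
Conditions: TBSCl, imidazole, DMF, rt
Reagents that add atoms: tert-butyldimethylsilyl chloride, CC(C)(C)[Si](C)(C)Cl
Why: Routine silylation of a secondary allylic alcohol that installs the bulky β-face group used as control element in steps 4 and 12.

**Step 4**
Reactants: 4 (S)-tert-butyl[(3-iodo-2-methylcyclohex-2-en-1-yl)oxy]dimethylsilane; 5 allyl alcohol
Product: 7 (2R,3S)-2-allyl-3-(tert-butyldimethylsilyloxy)-2-methylcyclohexan-1-one, via allyl vinyl ether 6 (not isolated)
Conditions: CuI (10 mol %), 3,4,7,8-tetramethyl-1,10-phenanthroline (20 mol %), Cs2CO3, o-xylene, 120 → 140 °C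
Reagents that add atoms: none
Why: Ullmann-type copper-catalysed C–O vinylation followed in the same pot by an aliphatic Claisen rearrangement (a known domino process for vinyl iodides and allylic alcohols); the [3,3] shift runs on the face of C4=C5 opposite the pseudoaxial C3 silyl ether, setting quaternary C4 with allyl α and methyl β, and no enolate is formed that could expel the β-silyloxy group.

**Step 5**
Reactants: 7 (2R,3S)-2-allyl-3-(tert-butyldimethylsilyloxy)-2-methylcyclohexan-1-one
Product: 8 (2R,3S)-3-(tert-butyldimethylsilyloxy)-2-methyl-2-[(E)-prop-1-en-1-yl]cyclohexan-1-one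
Conditions: RuHCl(CO)(PPh3)3 (5 mol %), toluene, 110 °C
Reagents that add atoms: none
Why: Metal-hydride alkene isomerisation (insertion, then β-hydride elimination) moves the terminal alkene by one position and must stop at quaternary C4, giving the more stable E-propenyl group.

**Step 6**
Reactants: 8 (2R,3S)-3-(tert-butyldimethylsilyloxy)-2-methyl-2-[(E)-prop-1-en-1-yl]cyclohexan-1-one
Product: 10 (1S,2S)-2-(tert-butyldimethylsilyloxy)-1-methyl-6-oxocyclohexane-1-carbaldehyde, via secondary ozonide 9 (not isolated)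
Conditions: O3, CH2Cl2, −78 °C; then PPh3, −78 °C → rt
Reagents that add atoms: ozone, [O-][O+]=O
Why: Ozonolysis with reductive work-up cuts the only alkene and leaves C18 as the aldehyde under neutral conditions, so the non-enolisable β-keto aldehyde is not deformylated.

**Step 7**
Reactants: 10 (1S,2S)-2-(tert-butyldimethylsilyloxy)-1-methyl-6-oxocyclohexane-1-carbaldehyde
Product: 11 (1R,2S)-2-(tert-butyldimethylsilyloxy)-1-methyl-6-oxocyclohexane-1-carboxylic acid
Conditions: NaClO2, NaH2PO4, 2-methylbut-2-ene, t-BuOH/H2O, 0 °C; used at once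
Reagents that add atoms: sodium chlorite, [Na+].[O-]Cl=O
Why: Pinnick oxidation works on crowded aldehydes in a weakly acidic buffer, and the α,α-disubstituted β-keto acid is kept cold and carried on directly so that it does not decarboxylate.

**Step 8**
Reactants: 11 (1R,2S)-2-(tert-butyldimethylsilyloxy)-1-methyl-6-oxocyclohexane-1-carboxylic acid
Product: 12 2-(trimethylsilyl)ethyl (1R,2S)-2-(tert-butyldimethylsilyloxy)-1-methyl-6-oxocyclohexane-1-carboxylate
Conditions: Me3SiCH2CH2OH, PPh3, DIAD, THF, 0 °C → rt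
Reagents that add atoms: 2-(trimethylsilyl)ethanol, C[Si](C)(C)CCO
Why: Mitsunobu esterification makes the carboxylate the nucleophile at the primary carbon of the activated alcohol, so crowding at C18 is irrelevant and the β-keto acid sees neither heat nor base.

**Step 9**
Reactants: 12 2-(trimethylsilyl)ethyl (1R,2S)-2-(tert-butyldimethylsilyloxy)-1-methyl-6-oxocyclohexane-1-carboxylate
Product: 14 2-(trimethylsilyl)ethyl (1R,2S)-2-(tert-butyldimethylsilyloxy)-1,5-dimethyl-6-oxocyclohexane-1-carboxylate (epimers at ring C5 = labdane C10), via lithium enolate 13 (not isolated)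
Conditions: LiN(i-Pr)2, THF, −78 °C; then MeI, −78 → −20 °C
Reagents that add atoms: iodomethane, CI
Why: Ketone enolate alkylation at C10, the only enolisable position because C4 is quaternary; the new stereocentre does not matter since it becomes sp2 in step 10.

**Step 10**
Reactants: 14 2-(trimethylsilyl)ethyl (1R,2S)-2-(tert-butyldimethylsilyloxy)-1,5-dimethyl-6-oxocyclohexane-1-carboxylate
Product: 16 2-(trimethylsilyl)ethyl (1R,6S)-6-(tert-butyldimethylsilyloxy)-1,3-dimethyl-2-(trifluoromethylsulfonyloxy)cyclohex-2-ene-1-carboxylate, via potassium enolate 15 (not isolated)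
Conditions: KN(SiMe3)2, THF, −78 → 0 °C; then PhNTf2, −78 °C → rt
Reagents that add atoms: N-phenylbis(trifluoromethanesulfonimide), O=S(=O)(N(c1ccccc1)S(=O)(=O)C(F)(F)F)C(F)(F)F
Why: O-triflation of the single possible, tetrasubstituted enolate, as practised on 2,2,6-trisubstituted cyclohexanones, fixes the C5=C10 double bond.

**Step 11**
Reactants: 16 2-(trimethylsilyl)ethyl (1R,6S)-6-(tert-butyldimethylsilyloxy)-1,3-dimethyl-2-(trifluoromethylsulfonyloxy)cyclohex-2-ene-1-carboxylate
Product: 17 2-(trimethylsilyl)ethyl (1S,6S)-6-(tert-butyldimethylsilyloxy)-1,3-dimethyl-2-vinylcyclohex-2-ene-1-carboxylate (ring A diene: 3β-OTBS, 4β-CH3, 4α-ester)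
Conditions: Bu3SnCH=CH2, Pd(PPh3)4 (5 mol %), LiCl, THF, reflux
Reagents that add atoms: tributyl(vinyl)stannane, C=C[Sn](CCCC)(CCCC)CCCC
Why: Stille coupling of a hindered cyclohexenyl triflate with a vinylstannane in the presence of LiCl is the established way to 1-vinyl-2,6,6-trisubstituted cyclohexenes and is neutral towards both silicon groups.

**Step 12**
Reactants: 17 ring A diene; 18 methyl but-2-ynoate
Product: 19 11-methyl 18-[2-(trimethylsilyl)ethyl] 3β-(tert-butyldimethylsilyloxy)-12,13,14,15,16-pentanorlabda-5,8-diene-11,18-dioate (4β-CH3, 10β-CH3)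
Conditions: 18 (5 equiv), CH2Cl2, BHT (trace), 1.5 GPa, 50 °C
Reagents that add atoms: none
Why: Concerted but asynchronous normal-demand [4+2] cycloaddition of the s-cis diene C10=C5–C6=C7 with the ynoate, the same reaction type as the addition of acetylenic esters to 2,6,6-trimethyl-1-vinylcyclohexene that opens the drimane series. Ring B closes by intermolecular six-membered [4+2] ring formation, C7–C8 and C9–C10 forming suprafacially on one diene face, and the resulting 1,4-cyclohexadiene is safe from later aromatisation because C10 carries four carbon substituents. Regioselectivity is needed and comes from the leading bond, which joins the electrophilic β-carbon of 18 to the unhindered and most nucleophilic terminus C7, so the ester-bearing α-carbon ends on C10. The only new stereocentre, C10, is fixed by the diene face: the 3β-OTBS and 4β-methyl groups lie on the β face in either half-chair of ring A, so 18 should approach from the α face and the inside methyl C20 swings to β. Pressure is used instead of strong heating or a hard Lewis acid because but-2-ynoate is much less reactive than acetylenedicarboxylate; the negative activation volume supplies the acceleration, the 1,5-hydrogen shift of the diene stays slow at 50 °C, and the silyl ether and silylethyl ester are untouched.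

**Step 13**
Reactants: 19 5,8-diene diester
Product: 20 11-methyl 18-[2-(trimethylsilyl)ethyl] 3β-(tert-butyldimethylsilyloxy)-12,13,14,15,16-pentanorlabd-8-ene-11,18-dioate (5α-H, trans-decalin)
Conditions: H2 (1 atm), 10 % Pd/C, EtOAc, rt
Reagents that add atoms: none
Why: Heterogeneous hydrogenation takes the trisubstituted C5=C6 in preference to the tetrasubstituted, ester-conjugated C8=C9; the axial methyls C19 and C20 shield the β face, so hydrogen should arrive from α and set 5α-H.

**Step 14**
Reactants: 20 8-ene diester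
Product: 22 11-methyl 18-[2-(trimethylsilyl)ethyl] 3β-(tert-butyldimethylsilyloxy)-12,13,14,15,16-pentanorlabd-8(17)-ene-11,18-dioate (5α-H, 9α-H), via lithium dienolate 21 (not isolated)
Conditions: LiN(i-Pr)2 (1.5 equiv), THF/DMPU, −78 → −30 °C; then AcOH, −78 °C
Reagents that add atoms: none
Why: Deconjugative protonation of an enoate: the amide bound to the ester carbonyl removes a proton from C17, which is cis to the ester across C8=C9, and kinetic α-protonation from the face opposite axial C20 should give 9α-H, an equatorial ester and the C8=C17 methylene.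

**Step 15**
Reactants: 22 8(17)-ene diester
Product: 23 2-(trimethylsilyl)ethyl 3β-(tert-butyldimethylsilyloxy)-11-hydroxy-12,13,14,15,16-pentanorlabd-8(17)-en-18-oate
Conditions: i-Bu2AlH (2.3 equiv), CH2Cl2, −78 °C; aq. potassium sodium tartrate work-up
Reagents that add atoms: none
Why: Chemoselective ester reduction: the bulky aluminium hydride should reach the C11 methyl ester on secondary C9 well before the C18 ester, which sits on quaternary C4 between the OTBS group and the ring fusion.

**Step 16**
Reactants: 23 11-alcohol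
Product: 24 2-(trimethylsilyl)ethyl 3β-(tert-butyldimethylsilyloxy)-11-(phenylthio)-12,13,14,15,16-pentanorlabd-8(17)-en-18-oate
Conditions: PhSSPh, n-Bu3P, THF, rt → 50 °C
Reagents that add atoms: diphenyl disulfide, c1ccc(SSc2ccccc2)cc1
Why: Phosphine–disulfide redox condensation (Hata reaction) activates the primary alcohol as an alkoxyphosphonium ion that the very nucleophilic, weakly basic thiolate displaces by SN2 even at β-branched C11.

**Step 17**
Reactants: 24 11-sulfide
Product: 25 2-(trimethylsilyl)ethyl 3β-hydroxy-11-(phenylthio)-12,13,14,15,16-pentanorlabd-8(17)-en-18-oate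
Conditions: HF·pyridine, pyridine, THF, 0 °C → rt
Reagents that add atoms: none
Why: Buffered HF cleaves O–Si bonds but leaves the C–Si bond of the silylethyl ester, which needs naked fluoride, and it is too weakly acidic to move the exocyclic alkene.

**Step 18**
Reactants: 25 3β-hydroxy sulfide
Product: 26 2-(trimethylsilyl)ethyl 3-oxo-11-(phenylsulfonyl)-12,13,14,15,16-pentanorlabd-8(17)-en-18-oate
Conditions: n-Pr4NRuO4 (10 mol %), NMO (5 equiv), 4 Å molecular sieves, CH2Cl2/MeCN, rt
Reagents that add atoms: N-methylmorpholine N-oxide, C[N+]1([O-])CCOCC1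
Why: Ley–Griffith conditions oxidise secondary alcohols to ketones and are also known to take sulfides to sulfones without touching isolated alkenes, so both changes are made in one operation while C18 stays esterified and the β-keto ester cannot decarboxylate.

**Step 19**
Reactants: 26 3-oxo sulfone
Product: 27 2-(trimethylsilyl)ethyl 3α-hydroxy-11-(phenylsulfonyl)-12,13,14,15,16-pentanorlabd-8(17)-en-18-oate
Conditions: LiBH(s-Bu)3, THF, −78 °C
Reagents that add atoms: none
Why: The bulky trialkylborohydride attacks 4,4-disubstituted 3-ketones of trans-decalins along the equatorial trajectory, avoiding axial 1α-H and 5α-H, which sets the axial 3α-alcohol of the target and leaves ester and sulfone alone.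

**Step 20**
Reactants: 28 3-methylbut-2-en-1-ol
Product: 29 tert-butyldimethyl[(3-methylbut-2-en-1-yl)oxy]silane
Conditions: TBSCl, imidazole, CH2Cl2, rt
Reagents that add atoms: tert-butyldimethylsilyl chloride, CC(C)(C)[Si](C)(C)Cl
Why: Routine silylation gives the future C15 oxygen a group that survives carbanions and amalgam and leaves with fluoride in the last step.

**Step 21**
Reactants: 29 prenyl TBS ether
Product: 30 (E)-4-(tert-butyldimethylsilyloxy)-2-methylbut-2-en-1-ol
Conditions: SeO2 (0.1 equiv), t-BuOOH, CH2Cl2, 0 °C → rt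
Reagents that add atoms: tert-butyl hydroperoxide, CC(C)(C)OO
Why: Riley allylic oxidation (ene reaction, then [2,3] shift) of a trisubstituted alkene selectively hydroxylates the E-methyl group, which fixes the 13E geometry.

**Step 22**
Reactants: 30 (E)-allylic alcohol
Product: 31 (E)-[(4-bromo-3-methylbut-2-en-1-yl)oxy](tert-butyl)dimethylsilane
Conditions: CBr4, PPh3, CH2Cl2, −20 → 0 °C
Reagents that add atoms: carbon tetrabromide, BrC(Br)(Br)Br
Why: Appel bromination converts the primary allylic alcohol by SN2 under neutral conditions, without allylic transposition, E/Z scrambling or loss of the silyl ether.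

**Step 23**
Reactants: 27 3α-hydroxy sulfone; 31 (E)-allylic bromide
Product: 33 2-(trimethylsilyl)ethyl 15-(tert-butyldimethylsilyloxy)-3α-hydroxy-11-(phenylsulfonyl)labda-8(17),13E-dien-18-oate (C11 epimers), via dilithio sulfone 32 (not isolated)
Conditions: n-BuLi (2.2 equiv), THF/DMPU, −78 °C; then 31, −78 → −40 °C
Reagents that add atoms: none
Why: Alkylation of an α-sulfonyl carbanion by a primary allylic bromide (SN2, geometry retained) forms C11–C12; the hindered axial alkoxide formed by the first equivalent of base is much the poorer nucleophile, and the new C11 centre is erased in step 24.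

**Step 24**
Reactants: 33 alkylated sulfone
Product: 34 2-(trimethylsilyl)ethyl 15-(tert-butyldimethylsilyloxy)-3α-hydroxylabda-8(17),13E-dien-18-oate
Conditions: Na(Hg) (6 % Na), Na2HPO4, MeOH/THF, −20 → 0 °C
Reagents that add atoms: none
Why: Buffered reductive desulfonylation by electron transfer cleaves the alkyl–SO2Ph bond; there is no β-leaving group, and isolated alkenes, the allylic silyl ether and the crowded ester are inert.

**Step 25**
Reactants: 34 3α-alcohol
Product: 35 2-(trimethylsilyl)ethyl 3α-acetoxy-15-(tert-butyldimethylsilyloxy)labda-8(17),13E-dien-18-oate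
Conditions: Ac2O, DMAP, Et3N, CH2Cl2, rt
Reagents that add atoms: acetic anhydride, CC(=O)OC(C)=O
Why: DMAP-catalysed acylation reaches the only free hydroxyl, the axial 3α-OH, with retention at C3 while C15 and C18 are still masked.

**Step 26**
Reactants: 35 fully protected acetate
Product: 36 (3R,4S,5R,9S,10R,13E)-3α-acetoxy-15-hydroxylabda-8(17),13-dien-18-oic acid (target)
Conditions: n-Bu4NF, THF, 0 °C → rt; pH 4 buffer work-up
Reagents that add atoms: none
Why: Fluoride attacks both silicon atoms: fragmentation to ethene and Me3SiF frees the C18 carboxylate without any attack at the crowded carbonyl, the C15 silyl ether falls off, and the hindered 3α-acetate should survive.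

**Compound list**
1 | 2-methylcyclohexane-1,3-dione | CC1C(=O)CCCC1=O | starting material
2 | 3-iodo-2-methylcyclohex-2-en-1-one | CC1=C(I)CCCC1=O | intermediate
3 | (S)-3-iodo-2-methylcyclohex-2-en-1-ol | C1CC[C@H](O)C(C)=C1I | intermediate
4 | (S)-tert-butyl[(3-iodo-2-methylcyclohex-2-en-1-yl)oxy]dimethylsilane | C1CC[C@H](O[Si](C)(C)C(C)(C)C)C(C)=C1I | intermediate
5 | allyl alcohol | C=CCO | starting material
6 | (S)-{[3-(allyloxy)-2-methylcyclohex-2-en-1-yl]oxy}(tert-butyl)dimethylsilane (allyl vinyl ether, not isolated) | C1CC[C@H](O[Si](C)(C)C(C)(C)C)C(C)=C1OCC=C | intermediate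
7 | (2R,3S)-2-allyl-3-(tert-butyldimethylsilyloxy)-2-methylcyclohexan-1-one | O=C1CCC[C@H](O[Si](C)(C)C(C)(C)C)[C@@]1(C)CC=C | intermediate
8 | (2R,3S)-3-(tert-butyldimethylsilyloxy)-2-methyl-2-[(E)-prop-1-en-1-yl]cyclohexan-1-one | O=C1CCC[C@H](O[Si](C)(C)C(C)(C)C)[C@@]1(C)/C=C/C | intermediate
9 | secondary ozonide of 8 (1,2,4-trioxolane, not isolated) | O=C1CCC[C@H](O[Si](C)(C)C(C)(C)C)[C@@]1(C)C2OOC(C)O2 | intermediate
10 | (1S,2S)-2-(tert-butyldimethylsilyloxy)-1-methyl-6-oxocyclohexane-1-carbaldehyde | O=C1CCC[C@H](O[Si](C)(C)C(C)(C)C)[C@@]1(C)C=O | intermediate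
11 | (1R,2S)-2-(tert-butyldimethylsilyloxy)-1-methyl-6-oxocyclohexane-1-carboxylic acid | O=C1CCC[C@H](O[Si](C)(C)C(C)(C)C)[C@@]1(C)C(=O)O | intermediate
12 | 2-(trimethylsilyl)ethyl (1R,2S)-2-(tert-butyldimethylsilyloxy)-1-methyl-6-oxocyclohexane-1-carboxylate | O=C1CCC[C@H](O[Si](C)(C)C(C)(C)C)[C@@]1(C)C(=O)OCC[Si](C)(C)C | intermediate
13 | lithium enolate of 12 (not isolated) | [Li+].[O-]C1=CCC[C@H](O[Si](C)(C)C(C)(C)C)[C@@]1(C)C(=O)OCC[Si](C)(C)C | intermediate
14 | 2-(trimethylsilyl)ethyl (1R,2S)-2-(tert-butyldimethylsilyloxy)-1,5-dimethyl-6-oxocyclohexane-1-carboxylate (C10 epimers) | O=C1C(C)CC[C@H](O[Si](C)(C)C(C)(C)C)[C@@]1(C)C(=O)OCC[Si](C)(C)C | intermediate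
15 | potassium enolate of 14 (not isolated) | [K+].[O-]C1=C(C)CC[C@H](O[Si](C)(C)C(C)(C)C)[C@@]1(C)C(=O)OCC[Si](C)(C)C | intermediate
16 | 2-(trimethylsilyl)ethyl (1R,6S)-6-(tert-butyldimethylsilyloxy)-1,3-dimethyl-2-(trifluoromethylsulfonyloxy)cyclohex-2-ene-1-carboxylate | FC(F)(F)S(=O)(=O)OC1=C(C)CC[C@H](O[Si](C)(C)C(C)(C)C)[C@@]1(C)C(=O)OCC[Si](C)(C)C | intermediate
17 | 2-(trimethylsilyl)ethyl (1S,6S)-6-(tert-butyldimethylsilyloxy)-1,3-dimethyl-2-vinylcyclohex-2-ene-1-carboxylate (ring A diene) | C=CC1=C(C)CC[C@H](O[Si](C)(C)C(C)(C)C)[C@@]1(C)C(=O)OCC[Si](C)(C)C | intermediate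
18 | methyl but-2-ynoate | CC#CC(=O)OC | starting material
19 | 11-methyl 18-[2-(trimethylsilyl)ethyl] 3β-(tert-butyldimethylsilyloxy)-12,13,14,15,16-pentanorlabda-5,8-diene-11,18-dioate | CC1=C(C(=O)OC)[C@@]2(C)CC[C@H](O[Si](C)(C)C(C)(C)C)[C@@](C)(C(=O)OCC[Si](C)(C)C)C2=CC1 | intermediate
20 | 11-methyl 18-[2-(trimethylsilyl)ethyl] 3β-(tert-butyldimethylsilyloxy)-12,13,14,15,16-pentanorlabd-8-ene-11,18-dioate (5α-H) | CC1=C(C(=O)OC)[C@@]2(C)CC[C@H](O[Si](C)(C)C(C)(C)C)[C@@](C)(C(=O)OCC[Si](C)(C)C)[C@@H]2CC1 | intermediate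
21 | lithium dienolate of 20 (C8=C17, C9=C11; not isolated) | C=C1CC[C@@H]2[C@](C)(CC[C@H](O[Si](C)(C)C(C)(C)C)[C@@]2(C)C(=O)OCC[Si](C)(C)C)C1=C(OC)[O-].[Li+] | intermediate
22 | 11-methyl 18-[2-(trimethylsilyl)ethyl] 3β-(tert-butyldimethylsilyloxy)-12,13,14,15,16-pentanorlabd-8(17)-ene-11,18-dioate (5α-H, 9α-H) | C=C1CC[C@@H]2[C@](C)(CC[C@H](O[Si](C)(C)C(C)(C)C)[C@@]2(C)C(=O)OCC[Si](C)(C)C)[C@H]1C(=O)OC | intermediate
23 | 2-(trimethylsilyl)ethyl 3β-(tert-butyldimethylsilyloxy)-11-hydroxy-12,13,14,15,16-pentanorlabd-8(17)-en-18-oate | C=C1CC[C@@H]2[C@](C)(CC[C@H](O[Si](C)(C)C(C)(C)C)[C@@]2(C)C(=O)OCC[Si](C)(C)C)[C@H]1CO | intermediate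
24 | 2-(trimethylsilyl)ethyl 3β-(tert-butyldimethylsilyloxy)-11-(phenylthio)-12,13,14,15,16-pentanorlabd-8(17)-en-18-oate | C=C1CC[C@@H]2[C@](C)(CC[C@H](O[Si](C)(C)C(C)(C)C)[C@@]2(C)C(=O)OCC[Si](C)(C)C)[C@H]1CSc3ccccc3 | intermediate
25 | 2-(trimethylsilyl)ethyl 3β-hydroxy-11-(phenylthio)-12,13,14,15,16-pentanorlabd-8(17)-en-18-oate | C=C1CC[C@@H]2[C@](C)(CC[C@H](O)[C@@]2(C)C(=O)OCC[Si](C)(C)C)[C@H]1CSc3ccccc3 | intermediate
26 | 2-(trimethylsilyl)ethyl 3-oxo-11-(phenylsulfonyl)-12,13,14,15,16-pentanorlabd-8(17)-en-18-oate | C=C1CC[C@@H]2[C@](C)(CCC(=O)[C@@]2(C)C(=O)OCC[Si](C)(C)C)[C@H]1CS(=O)(=O)c3ccccc3 | intermediate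
27 | 2-(trimethylsilyl)ethyl 3α-hydroxy-11-(phenylsulfonyl)-12,13,14,15,16-pentanorlabd-8(17)-en-18-oate | C=C1CC[C@@H]2[C@](C)(CC[C@@H](O)[C@@]2(C)C(=O)OCC[Si](C)(C)C)[C@H]1CS(=O)(=O)c3ccccc3 | intermediate
28 | 3-methylbut-2-en-1-ol | CC(C)=CCO | starting material
29 | tert-butyldimethyl[(3-methylbut-2-en-1-yl)oxy]silane | CC(C)=CCO[Si](C)(C)C(C)(C)C | intermediate
30 | (E)-4-(tert-butyldimethylsilyloxy)-2-methylbut-2-en-1-ol | OC/C(C)=C/CO[Si](C)(C)C(C)(C)C | intermediate
31 | (E)-[(4-bromo-3-methylbut-2-en-1-yl)oxy](tert-butyl)dimethylsilane | BrC/C(C)=C/CO[Si](C)(C)C(C)(C)C | intermediate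
32 | dilithio derivative of 27 (3α-alkoxide, C11 carbanion; not isolated) | C=C1CC[C@@H]2[C@](C)(CC[C@@H]([O-])[C@@]2(C)C(=O)OCC[Si](C)(C)C)[C@H]1[CH-]S(=O)(=O)c3ccccc3.[Li+].[Li+] | intermediate
33 | 2-(trimethylsilyl)ethyl 15-(tert-butyldimethylsilyloxy)-3α-hydroxy-11-(phenylsulfonyl)labda-8(17),13E-dien-18-oate (C11 epimers) | C=C1CC[C@@H]2[C@](C)(CC[C@@H](O)[C@@]2(C)C(=O)OCC[Si](C)(C)C)[C@H]1C(C/C(C)=C/CO[Si](C)(C)C(C)(C)C)S(=O)(=O)c3ccccc3 | intermediate
34 | 2-(trimethylsilyl)ethyl 15-(tert-butyldimethylsilyloxy)-3α-hydroxylabda-8(17),13E-dien-18-oate | C=C1CC[C@@H]2[C@](C)(CC[C@@H](O)[C@@]2(C)C(=O)OCC[Si](C)(C)C)[C@H]1CC/C(C)=C/CO[Si](C)(C)C(C)(C)C | intermediate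
35 | 2-(trimethylsilyl)ethyl 3α-acetoxy-15-(tert-butyldimethylsilyloxy)labda-8(17),13E-dien-18-oate | C=C1CC[C@@H]2[C@](C)(CC[C@@H](OC(C)=O)[C@@]2(C)C(=O)OCC[Si](C)(C)C)[C@H]1CC/C(C)=C/CO[Si](C)(C)C(C)(C)C | intermediate
36 | 3α-acetoxy-15-hydroxylabda-8(17),13E-dien-18-oic acid, (3R,4S,5R,9S,10R) | C=C1CC[C@@H]2[C@](C)(CC[C@@H](OC(C)=O)[C@@]2(C)C(=O)O)[C@H]1CC/C(C)=C/CO | target

**Total step count:** 26.
**Longest linear sequence:** 23 steps (steps 1–19 and 23–26, from 1). Steps 20–22 make the side-chain bromide in parallel.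

**Three steps most likely to fail**

1. **Step 12.** The cycloaddition may stay too slow even under pressure, so that polymerisation or hydrogen-shift isomerisation of the diene takes over. Face selectivity may also erode if the temperature has to be raised. The fallback raises the electrophilicity of the four-carbon dienophile instead of forcing the conditions; it sets out from 17 and comes back at 19. But-2-ynal F1 is made by MnO2 oxidation of but-2-yn-1-ol. It is added to 17 with catalytic BF3·OEt2 in CH2Cl2 at −60 °C, where the aldehyde binds the Lewis acid in preference to the esters. The same two bonds and the same ring form and give the 5,8-dien-11-al F2. NaClO2/NaH2PO4/2-methylbut-2-ene then gives the 11-carboxylic acid F3, and Me3SiCHN2 in toluene/MeOH gives 19.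

2. **Step 4.** The C–O coupling may be sluggish at the tetrasubstituted vinyl iodide, or the silyl ether may be lost at the temperature of the rearrangement. The fallback sets C4 by desymmetrisation and the 3β-oxygen by directed hydride delivery; it sets out from 1 and comes back at 7. Tsuji–Trost C-allylation (allyl acetate, Pd(PPh3)4, Et3N, THF) gives 2-allyl-2-methylcyclohexane-1,3-dione F4. Baker's yeast (sucrose, water, 30 °C) reduces one carbonyl to the (2S,3S)-ketol F5. Its hydroxyl is cis to allyl and is therefore used as the future C5 oxygen. Evans–Tishchenko reduction (PhCHO, catalytic SmI2, THF, −10 °C) delivers hydride to the remaining ketone from the face of that oxygen. This gives the anti-diol monobenzoate F6, with the free hydroxyl cis to the methyl group. TBSOTf/2,6-lutidine gives the silyl ether benzoate F7, i-Bu2AlH removes the benzoate to give the alcohol F8, and Dess–Martin oxidation gives 7.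

3. **Step 15.** The two esters may not be discriminated well enough, leading to attack on the C18 ester or a stalled reduction at crowded C11. The fallback separates the two carboxyl groups by hydrolysis rate and reduces only an activated acyl group; it sets out from 22 and comes back at 23. Me3SnOH in 1,2-dichloroethane at 80 °C cleaves only the less hindered methyl ester, under near-neutral conditions that should not reconjugate the alkene, giving the 11-carboxylic acid F9. Isobutyl chloroformate/N-methylmorpholine in THF at −15 °C gives the mixed carbonic anhydride F10. NaBH4 in THF/water at 0 °C reduces this to 23 and does not touch the C18 ester or the alkene.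

**Further compounds**
F1 | step 12 | but-2-ynal | CC#CC=O
F2 | step 12 | 2-(trimethylsilyl)ethyl 3β-(tert-butyldimethylsilyloxy)-11-oxo-12,13,14,15,16-pentanorlabda-5,8-dien-18-oate | CC1=C(C=O)[C@@]2(C)CC[C@H](O[Si](C)(C)C(C)(C)C)[C@@](C)(C(=O)OCC[Si](C)(C)C)C2=CC1
F3 | step 12 | 3β-(tert-butyldimethylsilyloxy)-12,13,14,15,16-pentanorlabda-5,8-diene-11,18-dioic acid 18-[2-(trimethylsilyl)ethyl] ester | CC1=C(C(=O)O)[C@@]2(C)CC[C@H](O[Si](C)(C)C(C)(C)C)[C@@](C)(C(=O)OCC[Si](C)(C)C)C2=CC1
F4 | step 4 | 2-allyl-2-methylcyclohexane-1,3-dione | C=CCC1(C)C(=O)CCCC1=O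
F5 | step 4 | (2S,3S)-2-allyl-3-hydroxy-2-methylcyclohexan-1-one | O=C1CCC[C@H](O)[C@]1(C)CC=C
F6 | step 4 | 2-allyl-3-hydroxy-2-methylcyclohexyl benzoate (benzoate cis to allyl, hydroxyl cis to methyl) | O[C@H]1CCC[C@H](OC(=O)c2ccccc2)[C@]1(C)CC=C
F7 | step 4 | 2-allyl-3-(tert-butyldimethylsilyloxy)-2-methylcyclohexyl benzoate (same configuration) | CC(C)(C)[Si](C)(C)O[C@H]1CCC[C@H](OC(=O)c2ccccc2)[C@]1(C)CC=C
F8 | step 4 | 2-allyl-3-(tert-butyldimethylsilyloxy)-2-methylcyclohexan-1-ol (hydroxyl cis to allyl, silyloxy cis to methyl) | CC(C)(C)[Si](C)(C)O[C@H]1CCC[C@H](O)[C@]1(C)CC=C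
F9 | step 15 | 3β-(tert-butyldimethylsilyloxy)-12,13,14,15,16-pentanorlabd-8(17)-ene-11,18-dioic acid 18-[2-(trimethylsilyl)ethyl] ester | C=C1CC[C@@H]2[C@](C)(CC[C@H](O[Si](C)(C)C(C)(C)C)[C@@]2(C)C(=O)OCC[Si](C)(C)C)[C@H]1C(=O)O
F10 | step 15 | mixed anhydride of F9 with isobutyl hydrogen carbonate | C=C1CC[C@@H]2[C@](C)(CC[C@H](O[Si](C)(C)C(C)(C)C)[C@@]2(C)C(=O)OCC[Si](C)(C)C)[C@H]1C(=O)OC(=O)OCC(C)C
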